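**Retrosynthetic overview**
1. Target 38 comes from hydroquinone 37 by selective O-acetylation; C3=C(CH3)2 comes from a C3 ketone, the C4 propanoate chain from Mukaiyama–Michael addition to a C3-oxo-C4-methylidene unit, and C8–CH3 and C10–H from hydrogen-atom-transfer hydrogenation of C8=CH2 and C10=C1.
2. Key disconnection: ring B (C5–C6–C7–C8–C9–C10) is made from the cyclopentenone ring C8–C7–C6–C5–C10 of bicyclic enone 19 by a one-carbon ring expansion. C9, with its methyl, comes from 1,1-dibromoethane and is inserted into the C8–C10 bond; the resulting C8 enolate is benzylated by arene 5 in the same flask.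
3. Enabling feature: in ring B the carbonyl-level carbon C8 is bonded to quaternary C9, whose only non-ring substituents are CH3 and the arylmethyl group, and C9 is bonded to ring-fusion carbon C10, which can be carried as an sp2 carbon (C10=C1 in ring A). C9 can therefore be a carbenoid carbon, C10 the migrating alkenyl group, and the C8/C9 enolate an octalone-type dienolate that alkylates anti to the axial C5 methyl.
4. Enone 19 comes from 3-methylcyclopent-2-enone by copper-catalysed asymmetric conjugate addition (sets quaternary C5), α-methylenation, ring-closing metathesis (ring A) and allylic oxidation at C3.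
5. Order of ring formation: five-membered ring (purchased), then ring A (metathesis), then ring B (ring expansion); the arene is purchased as 4-methoxy-2-methylphenol.

Key step: step 11

Remark on the chemistry: carbons are numbered C1–C10 in the decalin (C5 and C10 ring fusion, C9 the arylmethyl-bearing carbon, C11 the benzylic CH2), β is the face of the C5 methyl, and stereocentres that are destroyed later (C3 in 18–26 and 33, C8 in 21–22, C10 in 14–15) are carried as mixtures and left undefined in the SMILES.

**Step 1**
Reactants: 1 4-methoxy-2-methylphenol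
Product: 2 2-hydroxy-5-methoxy-3-methylbenzaldehyde
Conditions: MgCl2, Et3N, (CH2O)n, MeCN, reflux; then 1 M HCl
Reagents that add atoms: paraformaldehyde (as formaldehyde), C=O
Why: Magnesium-phenoxide-directed ortho-formylation of a phenol can only occur at the single free ortho position, and no stereocentre is formed.

**Step 2**
Reactants: 2 2-hydroxy-5-methoxy-3-methylbenzaldehyde
Product: 3 2,5-dimethoxy-3-methylbenzaldehyde
Conditions: MeI, K2CO3, DMF, rt
Reagents that add atoms: iodomethane, CI
Why: Williamson O-methylation of the phenol, to which the aldehyde is inert.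

**Step 3**
Reactants: 3 2,5-dimethoxy-3-methylbenzaldehyde
Product: 4 (2,5-dimethoxy-3-methylphenyl)methanol
Conditions: NaBH4, MeOH, 0 °C
Reagents that add atoms: none
Why: Borohydride reduction of an aromatic aldehyde to the benzylic alcohol.

**Step 4**
Reactants: 4 (2,5-dimethoxy-3-methylphenyl)methanol
Product: 5 1-(bromomethyl)-2,5-dimethoxy-3-methylbenzene
Conditions: PBr3, Et2O, 0 °C
Reagents that add atoms: phosphorus tribromide, BrP(Br)Br
Why: Bromination of an electron-rich benzylic alcohol through its phosphite ester (SN2), giving the electrophile for step 11.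

**Step 5**
Reactants: 6 2,3-dibromoprop-1-ene; 7 allylmagnesium bromide
Product: 8 2-bromohexa-1,5-diene
Conditions: Et2O, 0 °C to rt
Reagents that add atoms: allylmagnesium bromide 7, C=CC[Mg]Br
Why: Grignard substitution at the allylic bromide, the vinylic bromide being inert, gives the alkenyl bromide that carries C1–C4.

**Step 6**
Reactants: 8 2-bromohexa-1,5-diene; 9 3-methylcyclopent-2-en-1-one
Product: 13 (R)-{[3-(hexa-1,5-dien-2-yl)-3-methylcyclopent-1-en-1-yl]oxy}trimethylsilane, via 2-lithiohexa-1,5-diene 10 (not isolated), via alkenyl(dimethyl)alane 11 (not isolated), via aluminium enolate 12 (not isolated)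
Conditions: t-BuLi (2 equiv), Et2O, −78 °C; Me2AlCl, −78 to −30 °C; CuTC (copper thiophene-2-carboxylate, C5H3CuO2S, 10 mol %), chiral phosphinamine Ph2P–N[CH(CH3)(2-naphthyl)]2 (11 mol %, the antipode that gives (R)-13), 9, Et2O/THF, −30 °C; then TMSOTf, −30 to 0 °C, non-aqueous work-up
Reagents that add atoms: 3-methylcyclopent-2-en-1-one 9, CC1=CC(=O)CC1; trimethylsilyl trifluoromethanesulfonate, C[Si](C)(C)OS(=O)(=O)C(F)(F)F
Why: Copper-catalysed asymmetric conjugate addition of an alkenylalane to a β-methyl cyclic enone should build quaternary C5 under ligand control, and O-silylation of the aluminium enolate fixes the enolate on the C10 side.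

**Step 7**
Reactants: 13 silyl enol ether from step 6
Product: 16 (S)-3-(hexa-1,5-dien-2-yl)-3-methyl-2-methylidenecyclopentan-1-one, via Mannich base 14 (not isolated), via ammonium iodide 15 (not isolated)
Conditions: Eschenmoser's salt, CH2Cl2, rt; then MeI; then sat. aq. NaHCO3, CH2Cl2, rt
Reagents that add atoms: N,N-dimethylmethyleneiminium iodide (Eschenmoser's salt), C=[N+](C)C.[I-]
Why: Mannich reaction of the silyl enol ether at C10, quaternisation and E1cB elimination should give the α-methylene ketone regiospecifically; the transient C10 stereocentre is destroyed.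

**Step 8**
Reactants: 16 α-methylene ketone from step 7
Product: 17 (S)-3a-methyl-4-methylidene-2,3,3a,4,5,6-hexahydro-1H-inden-1-one (C8 ketone, C10=C1, C4=CH2, quaternary C5)
Conditions: second-generation Grubbs catalyst (5 mol %), CH2Cl2 (0.01 M), 40 °C
Reagents that add atoms: none
Why: Ring-closing metathesis of the terminal alkene with the enone methylene closes six-membered ring A as the C10=C1 enone; the hindered C4 methylene cannot give a productive ring.

**Step 9**
Reactants: 17 bicyclic enone from step 8
Product: 18 (3aS)-5-hydroxy-3a-methyl-4-methylidene-2,3,3a,4,5,6-hexahydro-1H-inden-1-one (C3 carbinol, both epimers)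
Conditions: SeO2 (0.5 equiv), t-BuOOH, CH2Cl2, rt
Reagents that add atoms: selenium dioxide (oxygen carrier), O=[Se]=O; tert-butyl hydroperoxide, CC(C)(C)OO
Why: Selenium dioxide allylic oxidation (ene reaction, then [2,3]-sigmatropic shift) should hit the only allylic CH2 of the electron-rich exocyclic alkene (C3, since C5 is quaternary) and spare the electron-poor enone; the C3 configuration is not controlled and is erased in step 13.

**Step 10**
Reactants: 18 allylic alcohol from step 9
Product: 19 tert-butyldimethylsilyl ether of 18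
Conditions: TBSCl, imidazole, DMF, rt
Reagents that add atoms: tert-butyl(chloro)dimethylsilane, CC(C)(C)[Si](C)(C)Cl
Why: Silylation of the secondary allylic alcohol protects it against the bases of steps 11 and 12.

**Step 11**
Reactants: 19 silyl ether from step 10; 20 1,1-dibromoethane; 5 1-(bromomethyl)-2,5-dimethoxy-3-methylbenzene
Product: 24 octal-1(10)-en-8-one with C9 bearing β-CH3 and α-CH2Ar (Ar = 2,5-dimethoxy-3-methylphenyl), C3–OTBS, C4=CH2 and C5 β-CH3, via lithium alkoxide 21 (not isolated), via oxido carbenoid 22 (not isolated), via lithium dienolate 23 (not isolated)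
Conditions: 19, CH3CHBr2, THF, −95 °C, slow addition of LiN(i-Pr)2; n-BuLi (1.1 equiv), −95 to −30 °C; then DMPU, 5, −78 to 0 °C
Reagents that add atoms: 1,1-dibromoethane 20, CC(Br)Br; 1-(bromomethyl)-2,5-dimethoxy-3-methylbenzene 5, COc1cc(C)c(OC)c(CBr)c1
Why: LiN(i-Pr)2 lithiates 1,1-dibromoethane in the presence of 19, the carbenoid adds to the C8 carbonyl, and bromine–lithium exchange of alkoxide 21 with n-BuLi gives the β-oxido carbenoid 22, in which the C8–C10 bond migrates to the carbenoid carbon (the future C9) with loss of LiBr, so that the five-membered ring C8–C7–C6–C5–C10 becomes six-membered ring B and the regiodefined dienolate 23 (O–C8=C9–C10=C1) is formed. The closest known reaction type is the β-oxido carbenoid one-carbon ring enlargement of cyclic ketones by gem-dibromoalkyllithium reagents with trapping of the ring-enlarged enolate by an alkyl halide, combined here with the classical deconjugative α-alkylation of an octalone dienolate. Ring B is closed by a 1,2-shift (ring expansion by one carbon), not by a cyclisation, and no other ring is formed. The new quaternary stereocentre C9 is set when 5 attacks the planar dienolate at C9 from the α face, anti to the axial C5 methyl that is 1,3 to C9, so that the C9 methyl ends β and the arylmethyl group α. The step needs migration of C10 in preference to C7 and C-alkylation at C9 in preference to O-alkylation or γ-alkylation at C1: the sp2 carbon C10 has the higher migratory aptitude in carbenoid 1,2-shifts, and lithium dienolates react with benzylic bromides at the α carbon, after which quaternary C9 prevents reconjugation.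

**Step 12**
Reactants: 24 ketone from step 11
Product: 25 triene with C8=CH2 in place of the C8 ketone of 24
Conditions: Ph3PCH3Br (5 equiv), KOt-Bu (4.8 equiv), toluene, 90 °C
Reagents that add atoms: methyltriphenylphosphonium bromide, C[P+](c1ccccc1)(c1ccccc1)c1ccccc1.[Br-]
Why: Wittig methylenation of the hindered α-quaternary C8 ketone with excess ylide at elevated temperature; no stereocentre is formed.

**Step 13**
Reactants: 25 silyl ether from step 12
Product: 27 C3-oxo-C4-methylidene compound (C8=CH2, C10=C1 retained), via allylic alcohol 26 (not isolated)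
Conditions: Bu4NF, THF, rt; then Dess–Martin periodinane, NaHCO3, CH2Cl2, 0 °C
Reagents that add atoms: none
Why: Fluoride desilylation and buffered Dess–Martin oxidation of the allylic alcohol should give the α-methylene ketone and erase the C3 stereocentre without moving the C10=C1 double bond.

**Step 14**
Reactants: 27 α-methylene ketone from step 13; 28 1-methoxy-1-(trimethylsilyloxy)ethene
Product: 30 C3 ketone carrying the 4β-(3-methoxy-3-oxopropyl) chain (4α-H), via silyl enol ether 29 (not isolated)
Conditions: 28 (2 equiv), TMSOTf (10 mol %), CH2Cl2, −78 °C; then 1 M HCl, THF, 0 °C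
Reagents that add atoms: 1-methoxy-1-(trimethylsilyloxy)ethene 28, C=C(OC)O[Si](C)(C)C
Why: Mukaiyama–Michael addition to the unhindered exocyclic methylene installs the three-carbon ester chain, and protonation of the C3 silyl enol ether at C4 should occur on the α face, anti to the C5 methyl, giving the equatorial β chain that is also the thermodynamic epimer.

**Step 15**
Reactants: 30 keto ester from step 14
Product: 31 trans-decalin keto ester with 8β-CH3 and 10α-H
Conditions: Mn(dpm)3 (dpm = 2,2,6,6-tetramethylheptane-3,5-dionate, 10 mol %), PhSiH3, t-BuOOH, i-PrOH, 22 °C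
Reagents that add atoms: none
Why: Metal-hydride hydrogen-atom-transfer hydrogenation reduces the C8 methylene and the hindered C10=C1 alkene through tertiary radicals that should accept hydrogen on the α face, opposite the axial C5 and C9 methyls, giving the equatorial 8β-methyl and the trans ring fusion while ketone, ester and arene survive.

**Step 16**
Reactants: 31 keto ester from step 15; 32 S-phenyl 2-methylpropanethioate
Product: 34 methyl ester with C3=C(CH3)2, via spiro lactone 33 (not isolated)
Conditions: LiN(i-Pr)2, 32, THF, −78 °C; then 31, −78 to 0 °C; then silica gel, toluene, 110 °C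
Reagents that add atoms: S-phenyl 2-methylpropanethioate 32, CC(C)C(=O)Sc1ccccc1
Why: Aldol addition of the thioester enolate with in situ lactonisation to the β-lactone, then thermal decarboxylative [2+2] cycloreversion, places the tetrasubstituted C3=C(CH3)2 double bond regiospecifically and leaves C4 untouched.

**Step 17**
Reactants: 34 methyl ester from step 16
Product: 35 carboxylic acid (dimethyl ether of the hydroquinone)
Conditions: LiOH, THF/MeOH/H2O, rt; then 1 M HCl
Reagents that add atoms: lithium hydroxide, [Li+].[OH-]
Why: Saponification of the methyl ester; with no enolisable ketone left, C4 cannot epimerise.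

**Step 18**
Reactants: 35 acid from step 17
Product: 37 hydroquinone acid, via quinone 36 (not isolated)
Conditions: (NH4)2Ce(NO3)6 (2.5 equiv), MeCN/H2O, 0 °C; then Na2S2O4, EtOAc/H2O, rt
Reagents that add atoms: water, O
Why: Oxidative demethylation of the 1,4-dimethoxyarene to the para-quinone (the arene is oxidised far more easily than the tetrasubstituted alkene), then dithionite reduction to the hydroquinone.

**Step 19**
Reactants: 37 hydroquinone from step 18
Product: 38 target (CNP0144688.2)
Conditions: Ac2O (1.1 equiv), pyridine, CH2Cl2, −20 to 0 °C; aqueous work-up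
Reagents that add atoms: acetic anhydride, CC(=O)OC(C)=O
Why: Kinetic monoacetylation at the unhindered hydroxyl (flanked by two aromatic CH), the other hydroxyl being shielded by the ortho methyl and the bulky benzylic substituent; any mixed anhydride of the acid is hydrolysed on work-up.

**Compound list**
1 | 4-methoxy-2-methylphenol | Cc1cc(OC)ccc1O | starting material
2 | 2-hydroxy-5-methoxy-3-methylbenzaldehyde | COc1cc(C)c(O)c(C=O)c1 | intermediate
3 | 2,5-dimethoxy-3-methylbenzaldehyde | COc1cc(C)c(OC)c(C=O)c1 | intermediate
4 | (2,5-dimethoxy-3-methylphenyl)methanol | COc1cc(C)c(OC)c(CO)c1 | intermediate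
5 | 1-(bromomethyl)-2,5-dimethoxy-3-methylbenzene | COc1cc(C)c(OC)c(CBr)c1 | intermediate
6 | 2,3-dibromoprop-1-ene | C=C(Br)CBr | starting material
7 | allylmagnesium bromide | C=CC[Mg]Br | starting material
8 | 2-bromohexa-1,5-diene | C=CCCC(Br)=C | intermediate
9 | 3-methylcyclopent-2-en-1-one | CC1=CC(=O)CC1 | starting material
10 | 2-lithiohexa-1,5-diene | [Li]C(=C)CCC=C | intermediate
11 | (hexa-1,5-dien-2-yl)dimethylalane | C[Al](C)C(=C)CCC=C | intermediate
12 | dimethylaluminium enolate of (R)-3-(hexa-1,5-dien-2-yl)-3-methylcyclopentanone (C8–O, C8=C10) | C=CCCC(=C)[C@]1(C)CCC(O[Al](C)C)=C1 | intermediate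
13 | (R)-{[3-(hexa-1,5-dien-2-yl)-3-methylcyclopent-1-en-1-yl]oxy}trimethylsilane | C=CCCC(=C)[C@]1(C)CCC(O[Si](C)(C)C)=C1 | intermediate
14 | (3R)-2-[(dimethylamino)methyl]-3-(hexa-1,5-dien-2-yl)-3-methylcyclopentan-1-one (C2 epimers) | C=CCCC(=C)[C@]1(C)CCC(=O)C1CN(C)C | intermediate
15 | N-methyl quaternary ammonium iodide of 14 | C=CCCC(=C)[C@]1(C)CCC(=O)C1C[N+](C)(C)C.[I-] | intermediate
16 | (S)-3-(hexa-1,5-dien-2-yl)-3-methyl-2-methylidenecyclopentan-1-one | C=CCCC(=C)[C@]1(C)CCC(=O)C1=C | intermediate
17 | (S)-3a-methyl-4-methylidene-2,3,3a,4,5,6-hexahydro-1H-inden-1-one | C=C1CCC=C2C(=O)CC[C@@]12C | intermediate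
18 | (3aS)-5-hydroxy-3a-methyl-4-methylidene-2,3,3a,4,5,6-hexahydro-1H-inden-1-one (C3 epimers) | C=C1C(O)CC=C2C(=O)CC[C@@]12C | intermediate
19 | tert-butyldimethylsilyl ether of 18 | C=C1C(O[Si](C)(C)C(C)(C)C)CC=C2C(=O)CC[C@@]12C | intermediate
20 | 1,1-dibromoethane | CC(Br)Br | starting material
21 | lithium alkoxide of the C8 adduct of 19 with 1,1-dibromoethyllithium | C=C1C(O[Si](C)(C)C(C)(C)C)CC=C2C(O[Li])(C(C)(Br)Br)CC[C@@]12C | intermediate
22 | β-oxido carbenoid (C9 bearing Li, Br and CH3) | C=C1C(O[Si](C)(C)C(C)(C)C)CC=C2C(O[Li])(C(C)(Br)[Li])CC[C@@]12C | intermediate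
23 | ring-enlarged lithium dienolate (O–C8=C9(CH3)–C10=C1) | C=C1C(O[Si](C)(C)C(C)(C)C)CC=C2C(C)=C(O[Li])CC[C@@]12C | intermediate
24 | octal-1(10)-en-8-one: 9β-CH3, 9α-(2,5-dimethoxy-3-methylbenzyl), 5β-CH3, 4-methylidene, 3-OTBS | COc1cc(C)c(OC)c(C[C@]2(C)C3=CCC(O[Si](C)(C)C(C)(C)C)C(=C)[C@]3(C)CCC2=O)c1 | intermediate
25 | 8-methylidene analogue of 24 | COc1cc(C)c(OC)c(C[C@]2(C)C3=CCC(O[Si](C)(C)C(C)(C)C)C(=C)[C@]3(C)CCC2=C)c1 | intermediate
26 | C3 allylic alcohol from 25 | COc1cc(C)c(OC)c(C[C@]2(C)C3=CCC(O)C(=C)[C@]3(C)CCC2=C)c1 | intermediate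
27 | 3-oxo-4-methylidene compound (C8=CH2, C10=C1) | COc1cc(C)c(OC)c(C[C@]2(C)C3=CCC(=O)C(=C)[C@]3(C)CCC2=C)c1 | intermediate
28 | 1-methoxy-1-(trimethylsilyloxy)ethene | C=C(OC)O[Si](C)(C)C | starting material
29 | C3 trimethylsilyl enol ether of the Michael adduct | COc1cc(C)c(OC)c(C[C@]2(C)C3=CCC(O[Si](C)(C)C)=C(CCC(=O)OC)[C@]3(C)CCC2=C)c1 | intermediate
30 | 3-oxo compound with 4β-(3-methoxy-3-oxopropyl), 4α-H (C8=CH2, C10=C1) | COc1cc(C)c(OC)c(C[C@]2(C)C3=CCC(=O)[C@@H](CCC(=O)OC)[C@]3(C)CCC2=C)c1 | intermediate
31 | trans-decalin keto ester: 8β-CH3, 10α-H, 9β-CH3, 9α-CH2Ar, 5β-CH3, 4β-chain, C3 ketone | COc1cc(C)c(OC)c(C[C@]2(C)[C@H]3CCC(=O)[C@@H](CCC(=O)OC)[C@]3(C)CC[C@H]2C)c1 | intermediate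
32 | S-phenyl 2-methylpropanethioate | CC(C)C(=O)Sc1ccccc1 | starting material
33 | spiro β-lactone at C3 (3,3-dimethyloxetan-2-one) | COc1cc(C)c(OC)c(C[C@]2(C)[C@H]3CCC4(OC(=O)C4(C)C)[C@@H](CCC(=O)OC)[C@]3(C)CC[C@H]2C)c1 | intermediate
34 | methyl ester with C3=C(CH3)2 | COc1cc(C)c(OC)c(C[C@]2(C)[C@H]3CCC(=C(C)C)[C@@H](CCC(=O)OC)[C@]3(C)CC[C@H]2C)c1 | intermediate
35 | carboxylic acid, 2,5-dimethoxyarene | COc1cc(C)c(OC)c(C[C@]2(C)[C@H]3CCC(=C(C)C)[C@@H](CCC(=O)O)[C@]3(C)CC[C@H]2C)c1 | intermediate
36 | 2-methyl-6-alkyl-1,4-benzoquinone acid | O=C1C=C(C)C(=O)C(C[C@]2(C)[C@H]3CCC(=C(C)C)[C@@H](CCC(=O)O)[C@]3(C)CC[C@H]2C)=C1 | intermediate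
37 | hydroquinone acid | Oc1cc(C)c(O)c(C[C@]2(C)[C@H]3CCC(=C(C)C)[C@@H](CCC(=O)O)[C@]3(C)CC[C@H]2C)c1 | intermediate
38 | target: 4-O-acetyl hydroquinone acid, CNP0144688.2 | CC(=O)Oc1cc(C)c(O)c(C[C@]2(C)[C@H]3CCC(=C(C)C)[C@@H](CCC(=O)O)[C@]3(C)CC[C@H]2C)c1 | target

**Step count**
Total steps: 19. Longest linear sequence: 15 steps (steps 5 to 19); the arene branch (steps 1 to 4) joins at step 11.

**Steps most likely to fail**

Step 11. The process at risk is the carbenoid 1,2-shift: the C7 methylene may migrate instead of C10, the methyl-bearing carbenoid may collapse by a 1,2-hydride shift, the amide base may enolise the enone, or the hindered dienolate may alkylate incompletely. The fallback sets out from 19 and separates ring enlargement from alkylation. 1-Lithio-1-(phenylselanyl)ethane (from 1,1-bis(phenylselanyl)ethane and n-BuLi, THF, −78 °C) should add to the C8 carbonyl to give the β-hydroxy selenide F1. AgBF4 on Al2O3 in CH2Cl2 should trigger the selenonium-type semipinacol ring enlargement with alkenyl migration to the α-methyl β,γ-unsaturated ketone F2. KOt-Bu in THF/t-BuOH then regenerates the same dienolate, and deconjugative benzylation with 5 comes back to the route at 24.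

Step 16. The process at risk is the addition of a bulky tertiary enolate to the hindered, enolisable C3 ketone (enolisation or retro-aldol instead of lactonisation). The fallback sets out from 31 and uses a McMurry cross-coupling with excess acetone (TiCl4, Zn, pyridine, THF, reflux), which should give the tetrasubstituted alkene directly and comes back at 34; it makes no new compound.

Step 6. The process at risk is facial selectivity and conversion in the conjugate addition of a functionalised α-branched alkenylalane to the cyclopentenone. The fallback sets out from 9 and builds the side chain after the stereocentre. Conjugate addition of i-Bu2Al–C(SiMe3)=CH2 (from ethynyltrimethylsilane and i-Bu2AlH) under a chiral N-heterocyclic carbene copper catalyst made from CuCl2·2H2O, with TMSOTf trapping, should give the silyl enol ether F3. Methylenation as in step 7 gives the α-methylene ketone F4, and N-iodosuccinimide in MeCN gives the vinyl iodide F5. Negishi coupling with but-3-enylzinc bromide (Pd(PPh3)4, THF) comes back to the route at 16.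

**Further compounds**
F1 | step 11 | β-hydroxy selenide: C8 adduct of 19 with 1-(phenylselanyl)ethyllithium | C=C1C(O[Si](C)(C)C(C)(C)C)CC=C2C(O)(C(C)[Se]c3ccccc3)CC[C@@]12C
F2 | step 11 | ring-enlarged 9-methyl octal-1(10)-en-8-one (C9 epimers), 3-OTBS, 4-methylidene | C=C1C(O[Si](C)(C)C(C)(C)C)CC=C2C(C)C(=O)CC[C@@]12C
F0 | step 16 | none | none
F3 | step 6 | trimethyl{[3-methyl-3-(1-(trimethylsilyl)vinyl)cyclopent-1-en-1-yl]oxy}silane, C5 as in 13 | C=C([Si](C)(C)C)[C@]1(C)CCC(O[Si](C)(C)C)=C1
F4 | step 6 | 3-methyl-2-methylidene-3-[1-(trimethylsilyl)vinyl]cyclopentan-1-one, C5 as in 16 | C=C([Si](C)(C)C)[C@]1(C)CCC(=O)C1=C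
F5 | step 6 | 3-(1-iodovinyl)-3-methyl-2-methylidenecyclopentan-1-one, C5 as in 16 | C=C(I)[C@]1(C)CCC(=O)C1=C
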